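**Plan**

- Retrosynthesis: after removal of the silyl and benzyl groups, ring C of unit 1 (the 4'-methoxy flavanone) is cut at C2–C3. The 1,4-diketone behind it is cut at C3–C3''. Unit 2 is cut at C2''–C1''' (aryl) and then at the chromone C2'' carbon (C2''–C3'' and O1''–C2'').
- Forward: ring C of unit 2 is made first as a chromone, the C2'' aryl group is added, the C3''–C3 bond joins the two phloroacetophenone halves, and ring C of unit 1 closes last by C2–C3 bond formation.
- Stereochemistry: C2'' (R) comes from a chiral palladium catalyst and C3'' (S) from enolate alkylation anti to the C2'' aryl group. C2 and C3 (S,S, cis) are set together in the ring closure: cis from the Z enol acetate and E oxocarbenium geometries, absolute sense relayed from C3''.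
- Enabling feature: in ring C of unit 1, O1–C2(H)(4-methoxyphenyl) is a 4-methoxybenzyl ether of the ring A phenol oxygen, and C2 adjoins C3, the α-carbon of the C4 ketone. Removing hydride from C2 therefore puts an oxocarbenium carbon next to an enol carbon.

Key step: step 9

Assumption: (S)-t-BuPyOX is taken to give the 2R flavanone, by analogy with the face it selects on cyclic enones; if the sense proved opposite, the (R)-ligand would be used and nothing else would change.

Numbering: flavanone numbering throughout; unit 1 is the 4'-methoxy unit (O1, C2 to C8a), unit 2 carries double primes.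

**Route**

Step 1
Reactants: 1 2,4,6-trihydroxyacetophenone
Product: 2 1-[2,4-bis(benzyloxy)-6-hydroxyphenyl]ethanone
Conditions: BnBr (2.1 equiv), K2CO3 (2.2 equiv), DMF, 0 °C to rt
Reagents that add atoms: benzyl bromide, BrCc1ccccc1
Why: Williamson etherification; the hydroxyl hydrogen-bonded to the acetyl carbonyl is the least reactive and should stay free when two equivalents of halide are used.

Step 2
Reactants: 2 1-[2,4-bis(benzyloxy)-6-hydroxyphenyl]ethanone
Product: 4 5,7-bis(benzyloxy)-4H-chromen-4-one, via enaminone 3 (not isolated)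
Conditions: Me2NCH(OMe)2, toluene, 95 °C; then conc. HCl, CH2Cl2, rt
Reagents that add atoms: N,N-dimethylformamide dimethyl acetal, COC(OC)N(C)C
Why: Condensation at the methyl ketone gives the enaminone, and acid then promotes addition of the phenol to its β-carbon with loss of dimethylamine, the standard chromone synthesis from 2-hydroxyacetophenones.

Step 3
Reactants: 5 4-hydroxyphenylboronic acid
Product: 6 4-(triisopropylsilyloxy)phenylboronic acid
Conditions: iPr3SiCl, imidazole, DMF, rt; aqueous work-up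
Reagents that add atoms: chlorotriisopropylsilane, CC(C)[Si](Cl)(C(C)C)C(C)C
Why: Imidazole-mediated silylation of the phenol; any silyl ester formed at boron hydrolyses on aqueous work-up, and the silyl ether makes the later C2'' aryl ring a poorer donor than an alkoxyphenyl ring.

Step 4
Reactants: 4 5,7-bis(benzyloxy)-4H-chromen-4-one; 6 4-(triisopropylsilyloxy)phenylboronic acid
Product: 7 (2R)-5,7-bis(benzyloxy)-2-[4-(triisopropylsilyloxy)phenyl]chroman-4-one
Conditions: Pd(OCOCF3)2 (5 mol %), (S)-t-BuPyOX [(S)-4-tert-butyl-2-(pyridin-2-yl)-4,5-dihydrooxazole, 6 mol %], NH4PF6 (30 mol %), H2O (5 equiv), ClCH2CH2Cl, 60 °C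
Reagents that add atoms: none
Why: Asymmetric conjugate addition of an arylboronic acid to a chromone under divalent palladium/pyridine-oxazoline catalysis (transmetalation, carbopalladation, protonolysis of the palladium enolate by water); the tert-butyl group of the ligand shields one enone face in the carbopalladation, so the aryl group is delivered to give C2'' R.

Step 5
Reactants: 2 1-[2,4-bis(benzyloxy)-6-hydroxyphenyl]ethanone; 8 4-methoxybenzyl chloride
Product: 9 1-[2,4-bis(benzyloxy)-6-(4-methoxybenzyloxy)phenyl]ethanone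
Conditions: K2CO3, KI (cat.), DMF, 60 °C
Reagents that add atoms: none
Why: Williamson etherification of the chelated phenol, which needs only gentle heating with the reactive benzylic chloride.

Step 6
Reactants: 9 1-[2,4-bis(benzyloxy)-6-(4-methoxybenzyloxy)phenyl]ethanone
Product: 11 2-bromo-1-[2,4-bis(benzyloxy)-6-(4-methoxybenzyloxy)phenyl]ethanone, via trimethylsilyl enol ether 10 (not isolated)
Conditions: LiN(SiMe3)2, Me3SiCl, THF, −78 °C; pentane, filtration; then NBS, THF, −78 to 0 °C; product kept cold and used at once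
Reagents that add atoms: N-bromosuccinimide, O=C1CCC(=O)N1Br
Why: Enolisation at the only enolisable position and silylation give a silyl enol ether that reacts with NBS far faster than the trialkoxyarene does, so bromine should go to the α-carbon and not to ring A.

Step 7
Reactants: 7 (2R)-5,7-bis(benzyloxy)-2-[4-(triisopropylsilyloxy)phenyl]chroman-4-one; 11 2-bromo-1-[2,4-bis(benzyloxy)-6-(4-methoxybenzyloxy)phenyl]ethanone
Product: 13 (2R,3S)-3-{2-[2,4-bis(benzyloxy)-6-(4-methoxybenzyloxy)phenyl]-2-oxoethyl}-5,7-bis(benzyloxy)-2-[4-(triisopropylsilyloxy)phenyl]chroman-4-one, via lithium enolate 12 (not isolated)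
Conditions: LiN(SiMe3)2 (1.0 equiv), THF, −78 °C; then 11, −78 to −40 °C; AcOH quench at −78 °C
Reagents that add atoms: none
Why: SN2 alkylation of the kinetic lithium enolate by the phenacyl bromide, whose di-ortho-substituted carbonyl is shielded against Darzens-type addition; the electrophile enters anti to the C2'' aryl group and sets C3'' S (2'',3''-trans, also the more stable arrangement), while the low temperature holds back retro-oxa-Michael opening of the enolate.

Step 8
Reactants: 13 (2R,3S)-3-{2-[2,4-bis(benzyloxy)-6-(4-methoxybenzyloxy)phenyl]-2-oxoethyl}-5,7-bis(benzyloxy)-2-[4-(triisopropylsilyloxy)phenyl]chroman-4-one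
Product: 15 (Z)-1-[2,4-bis(benzyloxy)-6-(4-methoxybenzyloxy)phenyl]-2-[(2R,3S)-5,7-bis(benzyloxy)-4-oxo-2-[4-(triisopropylsilyloxy)phenyl]chroman-3-yl]vinyl acetate, via lithium Z-enolate 14 (not isolated)
Conditions: LiN(SiMe3)2 (1.1 equiv), THF, −78 °C; then Ac2O, −78 to 0 °C
Reagents that add atoms: acetic anhydride, CC(=O)OC(C)=O
Why: Kinetic deprotonation should take the open methylene next to the unit 1 ketone in preference to the shielded tertiary C3''–H and give the Z(O)-enolate usual for aryl alkyl ketones, which acetic anhydride acylates on oxygen with retention of geometry.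

Step 9
Reactants: 15 (Z)-1-[2,4-bis(benzyloxy)-6-(4-methoxybenzyloxy)phenyl]-2-[(2R,3S)-5,7-bis(benzyloxy)-4-oxo-2-[4-(triisopropylsilyloxy)phenyl]chroman-3-yl]vinyl acetate
Product: 18 (2S,3S,2''R,3''S)-5,7,5'',7''-tetrakis(benzyloxy)-4'-methoxy-4'''-(triisopropylsilyloxy)-3,3''-biflavanone, via oxocarbenium ion 16 (not isolated), via acetoxycarbenium ion 17 (not isolated)
Conditions: DDQ (2 equiv), 2,6-dichloropyridine (4 equiv), LiClO4, 4 Å MS, ClCH2CH2Cl, 0 °C to rt, dark
Reagents that add atoms: none
Why: Proposed new method: DDQ is expected to take hydride from the CH2 of the aryl 4-methoxybenzyl ether, whose oxygen sits on a ring A not yet conjugated to a ketone and whose cation is stabilised by the 4-methoxyphenyl ring, giving the (E)-oxocarbenium ion 16. C3 of the Z enol acetate then attacks C2 in a 6-(enolendo)-endo-trig closure, equivalent to a disrotatory 6π closure of the C2=O1–C8a=C4a–C4=C3 array, and the acetoxycarbenium ion 17 hands its acetyl group to 2,6-dichloropyridine or the reduced quinone to leave the C4 ketone; the closest known reaction type is the DDQ-mediated oxidative cyclisation of alkyl benzylic ethers bearing enol acetates to cis-2,6-disubstituted tetrahydropyran-4-ones, not yet shown for an aryl benzyl ether or for closure to a flavanone. Since the 4-methoxyphenyl group of the E ion and the C3'' substituent of the Z enol acetate both point away from the forming ring, C2 and C3 are set together as the cis pair. The absolute sense is predicted to come from C3'': the 4-methoxyphenyl group on the incoming carbon, cis to C3'', leaves room only for H3'' on that side, C2'' with its aryl group lies anti to the forming bond and the flat C4'' carbonyl sits beside the enol acetate oxygen, which exposes the C3 face that leads to 2S,3S. The step also needs chemoselectivity: benzyl aryl ethers are inert to DDQ at room temperature, and the tertiary C2''–H, next to the ketone-bearing C3'' and on the less donating silyloxyphenyl ring, should be oxidised more slowly than the primary benzylic C–H; the rival rotamer with H3'' turned toward the acetate would give the 2R,3R isomer, so the facial sense must be verified.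

Step 10
Reactants: 18 (2S,3S,2''R,3''S)-5,7,5'',7''-tetrakis(benzyloxy)-4'-methoxy-4'''-(triisopropylsilyloxy)-3,3''-biflavanone
Product: 19 (2S,3S,2''R,3''S)-5,7,5'',7''-tetrakis(benzyloxy)-4'''-hydroxy-4'-methoxy-3,3''-biflavanone
Conditions: HF·pyridine, pyridine, THF, 0 °C to rt
Reagents that add atoms: none
Why: Fluoride cleavage of the aryl silyl ether in a weakly acidic buffered medium that should not enolise C3 or C3''.

Step 11
Reactants: 19 (2S,3S,2''R,3''S)-5,7,5'',7''-tetrakis(benzyloxy)-4'''-hydroxy-4'-methoxy-3,3''-biflavanone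
Product: 20 (2S,3S,2''R,3''S)-5,7,5'',7'',4'''-pentahydroxy-4'-methoxy-3,3''-biflavanone (CNP0196568.4)
Conditions: H2 (1 atm), Pd/C (10 %), EtOAc–MeOH, rt
Reagents that add atoms: none
Why: Hydrogenolysis of the four aryl benzyl ethers at neutral pH; the deactivated 5-oxygenated aryl ketones and the ring C benzylic C–O bonds should survive these mild conditions, and no stereocenter is exposed to base.

**Compound list**

1 | 2,4,6-trihydroxyacetophenone | CC(=O)c1c(O)cc(O)cc1O | starting material
2 | 1-[2,4-bis(benzyloxy)-6-hydroxyphenyl]ethanone | CC(=O)c1c(O)cc(OCc2ccccc2)cc1OCc1ccccc1 | intermediate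
3 | (E)-1-[2,4-bis(benzyloxy)-6-hydroxyphenyl]-3-(dimethylamino)prop-2-en-1-one | CN(C)/C=C/C(=O)c1c(O)cc(OCc2ccccc2)cc1OCc1ccccc1 | intermediate (not isolated)
4 | 5,7-bis(benzyloxy)-4H-chromen-4-one | O=c1ccoc2cc(OCc3ccccc3)cc(OCc3ccccc3)c12 | intermediate
5 | 4-hydroxyphenylboronic acid | OB(O)c1ccc(O)cc1 | starting material
6 | 4-(triisopropylsilyloxy)phenylboronic acid | CC(C)[Si](Oc1ccc(B(O)O)cc1)(C(C)C)C(C)C | intermediate
7 | (2R)-5,7-bis(benzyloxy)-2-[4-(triisopropylsilyloxy)phenyl]chroman-4-one | O=C1C[C@H](c2ccc(O[Si](C(C)C)(C(C)C)C(C)C)cc2)Oc2cc(OCc3ccccc3)cc(OCc3ccccc3)c21 | intermediate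
8 | 4-methoxybenzyl chloride | COc1ccc(CCl)cc1 | starting material
9 | 1-[2,4-bis(benzyloxy)-6-(4-methoxybenzyloxy)phenyl]ethanone | CC(=O)c1c(OCc2ccc(OC)cc2)cc(OCc2ccccc2)cc1OCc1ccccc1 | intermediate
10 | trimethylsilyl enol ether of 9, 1-[2,4-bis(benzyloxy)-6-(4-methoxybenzyloxy)phenyl]-1-(trimethylsilyloxy)ethene | C=C(O[Si](C)(C)C)c1c(OCc2ccc(OC)cc2)cc(OCc2ccccc2)cc1OCc1ccccc1 | intermediate (not isolated)
11 | 2-bromo-1-[2,4-bis(benzyloxy)-6-(4-methoxybenzyloxy)phenyl]ethanone | BrCC(=O)c1c(OCc2ccc(OC)cc2)cc(OCc2ccccc2)cc1OCc1ccccc1 | intermediate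
12 | lithium enolate of 7, lithium (2R)-5,7-bis(benzyloxy)-2-[4-(triisopropylsilyloxy)phenyl]-2H-chromen-4-olate | [Li+].[O-]C1=C[C@H](c2ccc(O[Si](C(C)C)(C(C)C)C(C)C)cc2)Oc2cc(OCc3ccccc3)cc(OCc3ccccc3)c21 | intermediate (not isolated)
13 | (2R,3S)-3-{2-[2,4-bis(benzyloxy)-6-(4-methoxybenzyloxy)phenyl]-2-oxoethyl}-5,7-bis(benzyloxy)-2-[4-(triisopropylsilyloxy)phenyl]chroman-4-one | COc1ccc(COc2cc(OCc3ccccc3)cc(OCc3ccccc3)c2C(=O)C[C@@H]2C(=O)c3c(OCc4ccccc4)cc(OCc4ccccc4)cc3O[C@H]2c2ccc(O[Si](C(C)C)(C(C)C)C(C)C)cc2)cc1 | intermediate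
14 | lithium (Z)-enolate of 13 at the unit 1 ketone | [Li+].COc1ccc(COc2cc(OCc3ccccc3)cc(OCc3ccccc3)c2/C([O-])=C/[C@@H]2C(=O)c3c(OCc4ccccc4)cc(OCc4ccccc4)cc3O[C@H]2c2ccc(O[Si](C(C)C)(C(C)C)C(C)C)cc2)cc1 | intermediate (not isolated)
15 | (Z)-1-[2,4-bis(benzyloxy)-6-(4-methoxybenzyloxy)phenyl]-2-[(2R,3S)-5,7-bis(benzyloxy)-4-oxo-2-[4-(triisopropylsilyloxy)phenyl]chroman-3-yl]vinyl acetate | COc1ccc(COc2cc(OCc3ccccc3)cc(OCc3ccccc3)c2/C(OC(C)=O)=C/[C@@H]2C(=O)c3c(OCc4ccccc4)cc(OCc4ccccc4)cc3O[C@H]2c2ccc(O[Si](C(C)C)(C(C)C)C(C)C)cc2)cc1 | intermediate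
16 | (E)-aryl(4-methoxybenzylidene)oxonium ion from 15 | COc1ccc(/C=[O+]/c2cc(OCc3ccccc3)cc(OCc3ccccc3)c2/C(OC(C)=O)=C/[C@@H]2C(=O)c3c(OCc4ccccc4)cc(OCc4ccccc4)cc3O[C@H]2c2ccc(O[Si](C(C)C)(C(C)C)C(C)C)cc2)cc1 | intermediate (not isolated)
17 | cyclised C4 acetoxycarbenium ion, (2S,3S,2''R,3''S) | COc1ccc([C@H]2Oc3cc(OCc4ccccc4)cc(OCc4ccccc4)c3C(=[O+]C(C)=O)[C@H]2[C@@H]2C(=O)c3c(OCc4ccccc4)cc(OCc4ccccc4)cc3O[C@H]2c2ccc(O[Si](C(C)C)(C(C)C)C(C)C)cc2)cc1 | intermediate (not isolated)
18 | (2S,3S,2''R,3''S)-5,7,5'',7''-tetrakis(benzyloxy)-4'-methoxy-4'''-(triisopropylsilyloxy)-3,3''-biflavanone | COc1ccc([C@H]2Oc3cc(OCc4ccccc4)cc(OCc4ccccc4)c3C(=O)[C@H]2[C@@H]2C(=O)c3c(OCc4ccccc4)cc(OCc4ccccc4)cc3O[C@H]2c2ccc(O[Si](C(C)C)(C(C)C)C(C)C)cc2)cc1 | intermediate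
19 | (2S,3S,2''R,3''S)-5,7,5'',7''-tetrakis(benzyloxy)-4'''-hydroxy-4'-methoxy-3,3''-biflavanone | COc1ccc([C@H]2Oc3cc(OCc4ccccc4)cc(OCc4ccccc4)c3C(=O)[C@H]2[C@@H]2C(=O)c3c(OCc4ccccc4)cc(OCc4ccccc4)cc3O[C@H]2c2ccc(O)cc2)cc1 | intermediate
20 | (2S,3S,2''R,3''S)-5,7,5'',7'',4'''-pentahydroxy-4'-methoxy-3,3''-biflavanone | COc1ccc([C@H]2Oc3cc(O)cc(O)c3C(=O)[C@H]2[C@@H]2C(=O)c3c(O)cc(O)cc3O[C@H]2c2ccc(O)cc2)cc1 | target

**Step count**

Total: 11 steps. Longest linear sequence: 8 steps (steps 1, 2, 4, 7, 8, 9, 10, 11; the branch through steps 1, 5, 6 is equally long).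

**Steps most likely to fail**

Step 9. Oxidation of the electron-rich enol acetate or of C2''–H may outrun hydride abstraction at the aryl benzyl ether, or the closure may take the other face of C3.
- The fallback builds ring C of unit 1 by condensation chemistry and sets out from 13.
- Trifluoroacetic acid with pentamethylbenzene as cation trap (CH2Cl2, 0 °C) should remove only the 4-methoxybenzyl group and give the free phenol (2R,3S)-3-{2-[2,4-bis(benzyloxy)-6-hydroxyphenyl]-2-oxoethyl}-5,7-bis(benzyloxy)-2-[4-(triisopropylsilyloxy)phenyl]chroman-4-one F1.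
- Pyrrolidine-mediated aldol condensation of F1 with 4-methoxybenzaldehyde (MeOH, rt) should pass through the benzylidene diketone F2, which closes by 6-endo oxa-Michael addition of the phenol.
- Protonation of the resulting enol at C3 anti to the new C2 aryl group should favour the 2,3-cis flavanone, which would be separated from its C2/C3 isomers.
- The sequence comes back to the route at 18.

Step 7. The lithium enolate may open by retro-oxa-Michael elimination, eroding the C2'' configuration, or be quenched by proton transfer from the bromo ketone.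
- The fallback replaces the enolate by a neutral radical acceptor and sets out from 7.
- Soft enolisation (Me3SiOTf, Et3N, CH2Cl2, 0 °C) should give (2R)-5,7-bis(benzyloxy)-2-[4-(triisopropylsilyloxy)phenyl]-4-(trimethylsilyloxy)-2H-chromene F3.
- Visible-light photoredox coupling of F3 with 11 (tris(2-phenylpyridinato)iridium 1 mol %, 2,6-lutidine, MeCN, blue light, rt) generates the phenacyl radical, which should add to C3'' anti to the aryl group.
- Oxidation and desilylation of the adduct radical return the ketone, and the route is rejoined at 13.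

Step 8. Deprotonation at C3''–H, or proton transfer between the two enolisable sites before the slower O-acylation, may give regio- and geometric mixtures.
- The fallback traps the enolate as it forms and sets out from 13.
- LiN(SiMe3)2 is added to a premixed solution of 13 and Et3SiCl (THF, −78 °C), which should give the (Z)-triethylsilyl enol ether of the unit 1 ketone F4.
- F4 is freed from any regioisomer on triethylamine-deactivated silica.
- Acetyl fluoride with catalytic tetrabutylammonium difluorotriphenylsilicate (THF, −78 to 0 °C) then exchanges silyl for acetyl on oxygen with retention of geometry.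
- The sequence comes back to the route at 15.

**Further compounds**

F1 | step 9 | (2R,3S)-3-{2-[2,4-bis(benzyloxy)-6-hydroxyphenyl]-2-oxoethyl}-5,7-bis(benzyloxy)-2-[4-(triisopropylsilyloxy)phenyl]chroman-4-one | Oc1cc(OCc2ccccc2)cc(OCc2ccccc2)c1C(=O)C[C@@H]1C(=O)c2c(OCc3ccccc3)cc(OCc3ccccc3)cc2O[C@H]1c1ccc(O[Si](C(C)C)(C(C)C)C(C)C)cc1
F2 | step 9 | (E)-1-[2,4-bis(benzyloxy)-6-hydroxyphenyl]-2-[(2R,3S)-5,7-bis(benzyloxy)-4-oxo-2-[4-(triisopropylsilyloxy)phenyl]chroman-3-yl]-3-(4-methoxyphenyl)prop-2-en-1-one | COc1ccc(/C=C(/C(=O)c2c(O)cc(OCc3ccccc3)cc2OCc2ccccc2)[C@@H]2C(=O)c3c(OCc4ccccc4)cc(OCc4ccccc4)cc3O[C@H]2c2ccc(O[Si](C(C)C)(C(C)C)C(C)C)cc2)cc1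
F3 | step 7 | (2R)-5,7-bis(benzyloxy)-2-[4-(triisopropylsilyloxy)phenyl]-4-(trimethylsilyloxy)-2H-chromene | C[Si](C)(C)OC1=C[C@H](c2ccc(O[Si](C(C)C)(C(C)C)C(C)C)cc2)Oc2cc(OCc3ccccc3)cc(OCc3ccccc3)c21
F4 | step 8 | (Z)-triethylsilyl enol ether of 13 at the unit 1 ketone | COc1ccc(COc2cc(OCc3ccccc3)cc(OCc3ccccc3)c2/C(O[Si](CC)(CC)CC)=C/[C@@H]2C(=O)c3c(OCc4ccccc4)cc(OCc4ccccc4)cc3O[C@H]2c2ccc(O[Si](C(C)C)(C(C)C)C(C)C)cc2)cc1
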